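Ring A is built last. Its C5‑OH/C7‑O resorcinol pattern, with C6–H between the two oxygens, is fused across the C4a–C8a bond of ring C, which is the pattern a vinylketene and an ynol ether deliver. One photochemical operation on a 5‑aryl‑4‑pyranone carrying a diazoacetyl group at C2 (19) and (triisopropylsiloxy)acetylene (23) should form four C–C bonds (C8–C8a, C5–C6, C7–C8, C4a–C5) and the whole benzo ring, leaving the chelated 5‑OH free and the 7‑oxygen silylated. The precursor joins a kojic‑acid‑derived pyranone to a fully substituted ring B made from 2‑bromoisovanillin, with benzyl ethers on both phenols and a silyl ether on the tertiary alcohol.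

Key step: step 13

Assumption: 2‑bromo‑3‑hydroxy‑4‑methoxybenzaldehyde (1) is taken as a catalogue compound, whereas (triisopropylsiloxy)acetylene is not and is made in step 12.
Abbreviation: Ar = 2,4‑bis(benzyloxy)‑3‑{3‑[(tert‑butyldimethylsilyl)oxy]‑3‑methylbutyl}‑5‑methoxyphenyl. The target is achiral; the only sp3 stereocentres on the route (in 25 and 27) are transient and racemic.

Step 1
Reactants: 1 2‑bromo‑3‑hydroxy‑4‑methoxybenzaldehyde
Product: 2 3‑(benzyloxy)‑2‑bromo‑4‑methoxybenzaldehyde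
Conditions: BnBr, K2CO3, DMF, rt
Reagents that add atoms: benzyl bromide, BrCc1ccccc1
Why: Williamson ether synthesis on the only phenol; the benzyl ether is kept to the last step and later becomes the 4'‑O protecting group.

Step 2
Reactants: 3 2‑methylbut‑3‑en‑2‑ol
Product: 4 tert‑butyldimethyl[(2‑methylbut‑3‑en‑2‑yl)oxy]silane
Conditions: TBSOTf, 2,6‑lutidine, CH2Cl2, 0 °C → rt
Reagents that add atoms: tert‑butyldimethylsilyl trifluoromethanesulfonate, CC(C)(C)[Si](C)(C)OS(=O)(=O)C(F)(F)F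
Why: Silylation of a hindered tertiary alcohol with a silyl triflate and a non‑nucleophilic base is standard and gives an ether that withstands every later step up to the fluoride treatment.

Step 3
Reactants: 4 tert‑butyldimethyl[(2‑methylbut‑3‑en‑2‑yl)oxy]silane; 2 3‑(benzyloxy)‑2‑bromo‑4‑methoxybenzaldehyde
Product: 6 3‑(benzyloxy)‑2‑{3‑[(tert‑butyldimethylsilyl)oxy]‑3‑methylbutyl}‑4‑methoxybenzaldehyde, via alkyl‑9‑BBN borane 5 (not isolated)
Conditions: 4 (1.3 equiv), 9‑BBN (1.2 equiv), THF, 0 °C → rt; then 2 (1.0 equiv), Pd(OAc)2, SPhos, 3 M aq. K3PO4, THF, 60 °C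
Reagents that add atoms: 9‑borabicyclo[3.3.1]nonane, B1C2CCCC1CCC2 (its boron and carbons stay only in intermediate 5)
Why: Anti‑Markovnikov hydroboration of the terminal alkene followed by B‑alkyl Suzuki–Miyaura coupling installs the saturated side chain directly; the ortho‑formyl group speeds oxidative addition, SPhos handles the doubly ortho‑substituted bromide, and the aldehyde is spared because the alkene is in excess and no B–H remains.

Step 4
Reactants: 6 3‑(benzyloxy)‑2‑{3‑[(tert‑butyldimethylsilyl)oxy]‑3‑methylbutyl}‑4‑methoxybenzaldehyde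
Product: 8 3‑(benzyloxy)‑2‑{3‑[(tert‑butyldimethylsilyl)oxy]‑3‑methylbutyl}‑4‑methoxyphenol, via aryl formate 7 (not isolated)
Conditions: mCPBA, NaHCO3, CH2Cl2, 0 °C → rt; aq. Na2S2O3; then K2CO3 (cat.), MeOH, 0 °C
Reagents that add atoms: 3‑chloroperoxybenzoic acid, OOC(=O)c1cccc(Cl)c1
Why: Baeyer–Villiger (Dakin‑type) oxidation, in which the electron‑rich aryl group (para‑methoxy, ortho‑alkyl) migrates in preference to hydrogen, followed by mild methanolysis of the formate once the peracid has been quenched.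

Step 5
Reactants: 8 3‑(benzyloxy)‑2‑{3‑[(tert‑butyldimethylsilyl)oxy]‑3‑methylbutyl}‑4‑methoxyphenol
Product: 9 3‑(benzyloxy)‑6‑bromo‑2‑{3‑[(tert‑butyldimethylsilyl)oxy]‑3‑methylbutyl}‑4‑methoxyphenol
Conditions: NBS (1.0 equiv), i‑Pr2NH (cat.), CH2Cl2, −78 → 0 °C
Reagents that add atoms: N‑bromosuccinimide, BrN1C(=O)CCC1=O
Why: Electrophilic aromatic bromination directed by the free phenol, whose para position carries the methoxy group and whose other ortho position carries the side chain, so only C6 (also para to the benzyloxy group) is available to it.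

Step 6
Reactants: 9 3‑(benzyloxy)‑6‑bromo‑2‑{3‑[(tert‑butyldimethylsilyl)oxy]‑3‑methylbutyl}‑4‑methoxyphenol
Product: 10 1‑bromo‑2,4‑bis(benzyloxy)‑3‑{3‑[(tert‑butyldimethylsilyl)oxy]‑3‑methylbutyl}‑5‑methoxybenzene
Conditions: BnBr, K2CO3, DMF, 40 °C
Reagents that add atoms: benzyl bromide, BrCc1ccccc1
Why: Williamson ether synthesis on the remaining phenol; with both oxygens flanking the side chain benzylated, the tertiary alcohol cannot later close a chroman ring.

Step 7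
Reactants: 10 1‑bromo‑2,4‑bis(benzyloxy)‑3‑{3‑[(tert‑butyldimethylsilyl)oxy]‑3‑methylbutyl}‑5‑methoxybenzene
Product: 11 2‑Ar‑4,4,5,5‑tetramethyl‑1,3,2‑dioxaborolane
Conditions: B2pin2, PdCl2(dppf), KOAc, 1,4‑dioxane, 90 °C
Reagents that add atoms: bis(pinacolato)diboron, CC1(C)OB(OC1(C)C)B1OC(C)(C)C(C)(C)O1
Why: Miyaura borylation of an aryl bromide tolerates benzyl and silyl ethers and avoids an aryllithium next to a benzyloxy group.

Step 8
Reactants: 12 kojic acid (5‑hydroxy‑2‑(hydroxymethyl)‑4H‑pyran‑4‑one)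
Product: 13 6‑(hydroxymethyl)‑4‑oxo‑4H‑pyran‑3‑yl trifluoromethanesulfonate
Conditions: PhNTf2 (1.05 equiv), Et3N, MeCN/DMF, 0 °C → rt
Reagents that add atoms: N‑phenylbis(trifluoromethanesulfonimide), O=S(=O)(N(c1ccccc1)S(=O)(=O)C(F)(F)F)C(F)(F)F
Why: Chemoselective O‑sulfonylation, since only the acidic enolic 5‑OH is deprotonated by the amine and the mild triflimide reagent does not react with the neutral primary alcohol.

Step 9
Reactants: 13 6‑(hydroxymethyl)‑4‑oxo‑4H‑pyran‑3‑yl trifluoromethanesulfonate; 11 2‑Ar‑4,4,5,5‑tetramethyl‑1,3,2‑dioxaborolane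
Product: 14 5‑Ar‑2‑(hydroxymethyl)‑4H‑pyran‑4‑one
Conditions: Pd(OAc)2, SPhos, K3PO4, THF/H2O (10:1), 45 °C
Reagents that add atoms: none
Why: Suzuki–Miyaura coupling of an enol triflate activated by the adjacent pyranone carbonyl; a highly active catalyst at low temperature with a mild base limits triflate hydrolysis and protodeboronation.

Step 10
Reactants: 14 5‑Ar‑2‑(hydroxymethyl)‑4H‑pyran‑4‑one
Product: 16 5‑Ar‑4‑oxo‑4H‑pyran‑2‑carboxylic acid, via pyranone‑2‑carbaldehyde 15 (not isolated)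
Conditions: TEMPO (cat.), PhI(OAc)2 (2.5 equiv), MeCN/H2O (1:1), rt
Reagents that add atoms: water, O
Why: Oxoammonium (TEMPO) oxidation of the primary alcohol to the aldehyde, whose readily formed hydrate is oxidised on to the acid; the conditions are near neutral and leave benzyl ethers, the silyl ether and the electron‑rich ring untouched.

Step 11
Reactants: 16 5‑Ar‑4‑oxo‑4H‑pyran‑2‑carboxylic acid; 17 (trimethylsilyl)diazomethane
Product: 19 5‑Ar‑2‑(diazoacetyl)‑4H‑pyran‑4‑one, via acid chloride 18 (not isolated)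
Conditions: 1‑chloro‑N,N,2‑trimethylprop‑1‑en‑1‑amine, CH2Cl2, 0 °C → rt; concentrate; then 17 (2 equiv), THF/MeCN (1:1), 0 °C → rt
Reagents that add atoms: 1‑chloro‑N,N,2‑trimethylprop‑1‑en‑1‑amine, CC(C)=C(Cl)N(C)C (its chlorine stays only in intermediate 18)
Why: Neutral acid chloride formation with an α‑chloroenamine (no HCl, so the tertiary silyl ether is safe), then C‑acylation of the silyl diazomethane with loss of the silyl group (Arndt–Eistert‑type diazo ketone synthesis).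

Step 12
Reactants: 20 acetylene
Product: 23 (triisopropylsiloxy)acetylene, via ethynyllithium 21 (not isolated), via lithium ethynolate 22 (not isolated)
Conditions: n‑BuLi, THF, −78 °C (excess acetylene); t‑BuOOLi (from t‑BuOOH, LiHMDS, THF, −78 °C), −78 → 0 °C; then TIPSOTf, −78 → 0 °C; pentane work‑up, distillation
Reagents that add atoms: n‑butyllithium, [Li]CCCC (lithium of intermediates 21 and 22 only); tert‑butyl hydroperoxide, CC(C)(C)OO; triisopropylsilyl trifluoromethanesulfonate, CC(C)[Si](OS(=O)(=O)C(F)(F)F)(C(C)C)C(C)C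
Why: Electrophilic oxygenation of a lithium acetylide by lithium tert‑butyl peroxide gives the ynolate, which the bulky silyl triflate silylates on oxygen (acetylide oxidation–O‑silylation route to silyl ynol ethers).

Step 13
Reactants: 19 5‑Ar‑2‑(diazoacetyl)‑4H‑pyran‑4‑one; 23 (triisopropylsiloxy)acetylene
Product: 28 3‑Ar‑5‑hydroxy‑7‑[(triisopropylsilyl)oxy]‑4H‑chromen‑4‑one, via pyranonylketene 24 (not isolated), via 3‑siloxycyclobutenone 25 (not isolated), via dienylketene 26 (not isolated), via cyclohexadienone 27 (not isolated)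
Conditions: 23 (2.5 equiv), ClCH2CH2Cl, hν (390 nm LED), rt, until the diazo ketone is consumed; then 80 °C
Reagents that add atoms: none
Why: Proposed new method: Light absorbed by the diazo ketone expels N2 and the pyranone C2 shifts onto the diazo carbon (Wolff rearrangement, C8–C8a), giving ketene 24 whose vinyl partner is the pyranone C2=C3 bond; the polarised ynol ether 23 then adds in a stepwise [2+2], its nucleophilic CH to the ketene carbonyl carbon (C5–C6) and its oxygen‑bearing carbon to the ketene α‑carbon (C7–C8), to give cyclobutenone 25. Warming opens 25 by a reversible 4π‑electrocyclic cleavage to dienylketene 26, and ring A closes by a thermal, disrotatory 6π‑electrocyclisation of the ketene carbon onto pyranone C3 (C4a–C5), after which dienone 27, a 1,3‑dicarbonyl‑type tautomer, enolises to the phenol hydrogen‑bonded to C4=O. The closest known reaction is the Danheiser photochemical benzannulation of α,β‑unsaturated and heteroaryl diazomethyl ketones with siloxyalkynes to resorcinol monosilyl ethers; the extension is the use of a 4‑pyranone C=C bond as the unsaturated unit. No stereocentre is created, since the sp3 carbons of 25 and 27 are transient and lost on aromatisation. The step needs regioselectivity in the [2+2], which the oxygen‑induced polarity of 23 secures, and only one 6π terminus exists (C3, next to C4=O), so the ketene carbonyl must become the 5‑OH and the alkyne oxygen the 7‑oxygen. It also needs chemoselective excitation, secured by 390 nm light that the diazo ketone absorbs but the pyranone and benzyl ethers do not, while excess 23 outruns acylation of the chelated phenol by the ketene.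

Step 14
Reactants: 28 3‑Ar‑5‑hydroxy‑7‑[(triisopropylsilyl)oxy]‑4H‑chromen‑4‑one
Product: 29 3‑[2,4‑bis(benzyloxy)‑3‑(3‑hydroxy‑3‑methylbutyl)‑5‑methoxyphenyl]‑5,7‑dihydroxy‑4H‑chromen‑4‑one
Conditions: TBAF (excess), THF, 0 → 50 °C; aq. NH4Cl
Reagents that add atoms: none
Why: Fluoride‑induced desilylation cleaves the aryl silyl ether quickly and the tertiary silyl ether on warming; the tertiary alcohol is freed while both neighbouring phenols are still benzylated, so it cannot cyclise to a chroman.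

Step 15
Reactants: 29 3‑[2,4‑bis(benzyloxy)‑3‑(3‑hydroxy‑3‑methylbutyl)‑5‑methoxyphenyl]‑5,7‑dihydroxy‑4H‑chromen‑4‑one
Product: 30 3‑[2,4‑dihydroxy‑3‑(3‑hydroxy‑3‑methylbutyl)‑5‑methoxyphenyl]‑5,7‑dihydroxy‑4H‑chromen‑4‑one (CNP0277410.0)
Conditions: H2 (1 atm), 10% Pd/C, EtOAc/MeOH, rt, stopped when 29 is consumed
Reagents that add atoms: none
Why: Catalytic hydrogenolysis of the two aryl benzyl ethers under neutral conditions, which should leave the chromone C2=C3 bond and the acid‑sensitive tertiary alcohol/ortho‑phenol pair untouched.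

Compound list
1 | 2‑bromo‑3‑hydroxy‑4‑methoxybenzaldehyde (2‑bromoisovanillin) | COc1ccc(C=O)c(Br)c1O | starting material
2 | 3‑(benzyloxy)‑2‑bromo‑4‑methoxybenzaldehyde | COc1ccc(C=O)c(Br)c1OCc1ccccc1 | intermediate
3 | 2‑methylbut‑3‑en‑2‑ol | C=CC(C)(C)O | starting material
4 | tert‑butyldimethyl[(2‑methylbut‑3‑en‑2‑yl)oxy]silane | C=CC(C)(C)O[Si](C)(C)C(C)(C)C | intermediate
5 | 9‑{3‑[(tert‑butyldimethylsilyl)oxy]‑3‑methylbutyl}‑9‑borabicyclo[3.3.1]nonane (not isolated) | CC(C)(CCB1C2CCCC1CCC2)O[Si](C)(C)C(C)(C)C | intermediate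
6 | 3‑(benzyloxy)‑2‑{3‑[(tert‑butyldimethylsilyl)oxy]‑3‑methylbutyl}‑4‑methoxybenzaldehyde | COc1ccc(C=O)c(CCC(C)(C)O[Si](C)(C)C(C)(C)C)c1OCc1ccccc1 | intermediate
7 | 3‑(benzyloxy)‑2‑{3‑[(tert‑butyldimethylsilyl)oxy]‑3‑methylbutyl}‑4‑methoxyphenyl formate (not isolated) | COc1ccc(OC=O)c(CCC(C)(C)O[Si](C)(C)C(C)(C)C)c1OCc1ccccc1 | intermediate
8 | 3‑(benzyloxy)‑2‑{3‑[(tert‑butyldimethylsilyl)oxy]‑3‑methylbutyl}‑4‑methoxyphenol | COc1ccc(O)c(CCC(C)(C)O[Si](C)(C)C(C)(C)C)c1OCc1ccccc1 | intermediate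
9 | 3‑(benzyloxy)‑6‑bromo‑2‑{3‑[(tert‑butyldimethylsilyl)oxy]‑3‑methylbutyl}‑4‑methoxyphenol | COc1cc(Br)c(O)c(CCC(C)(C)O[Si](C)(C)C(C)(C)C)c1OCc1ccccc1 | intermediate
10 | 1‑bromo‑2,4‑bis(benzyloxy)‑3‑{3‑[(tert‑butyldimethylsilyl)oxy]‑3‑methylbutyl}‑5‑methoxybenzene | COc1cc(Br)c(OCc2ccccc2)c(CCC(C)(C)O[Si](C)(C)C(C)(C)C)c1OCc1ccccc1 | intermediate
11 | 2‑Ar‑4,4,5,5‑tetramethyl‑1,3,2‑dioxaborolane | COc1cc(B2OC(C)(C)C(C)(C)O2)c(OCc2ccccc2)c(CCC(C)(C)O[Si](C)(C)C(C)(C)C)c1OCc1ccccc1 | intermediate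
12 | kojic acid, 5‑hydroxy‑2‑(hydroxymethyl)‑4H‑pyran‑4‑one | OCc1cc(=O)c(O)co1 | starting material
13 | 6‑(hydroxymethyl)‑4‑oxo‑4H‑pyran‑3‑yl trifluoromethanesulfonate | OCc1cc(=O)c(OS(=O)(=O)C(F)(F)F)co1 | intermediate
14 | 5‑Ar‑2‑(hydroxymethyl)‑4H‑pyran‑4‑one | COc1cc(-c2coc(CO)cc2=O)c(OCc2ccccc2)c(CCC(C)(C)O[Si](C)(C)C(C)(C)C)c1OCc1ccccc1 | intermediate
15 | 5‑Ar‑4‑oxo‑4H‑pyran‑2‑carbaldehyde (not isolated) | COc1cc(-c2coc(C=O)cc2=O)c(OCc2ccccc2)c(CCC(C)(C)O[Si](C)(C)C(C)(C)C)c1OCc1ccccc1 | intermediate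
16 | 5‑Ar‑4‑oxo‑4H‑pyran‑2‑carboxylic acid | COc1cc(-c2coc(C(=O)O)cc2=O)c(OCc2ccccc2)c(CCC(C)(C)O[Si](C)(C)C(C)(C)C)c1OCc1ccccc1 | intermediate
17 | (trimethylsilyl)diazomethane | C[Si](C)(C)C=[N+]=[N-] | starting material
18 | 5‑Ar‑4‑oxo‑4H‑pyran‑2‑carbonyl chloride (not isolated) | COc1cc(-c2coc(C(=O)Cl)cc2=O)c(OCc2ccccc2)c(CCC(C)(C)O[Si](C)(C)C(C)(C)C)c1OCc1ccccc1 | intermediate
19 | 5‑Ar‑2‑(diazoacetyl)‑4H‑pyran‑4‑one | [N-]=[N+]=CC(=O)c1cc(=O)c(-c2cc(OC)c(OCc3ccccc3)c(CCC(C)(C)O[Si](C)(C)C(C)(C)C)c2OCc2ccccc2)co1 | intermediate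
20 | acetylene | C#C | starting material
21 | ethynyllithium (not isolated) | [Li]C#C | intermediate
22 | lithium ethynolate (not isolated) | [Li+].[O-]C#C | intermediate
23 | (triisopropylsiloxy)acetylene, ethynyloxytri(propan‑2‑yl)silane | C#CO[Si](C(C)C)(C(C)C)C(C)C | intermediate
24 | (5‑Ar‑4‑oxo‑4H‑pyran‑2‑yl)ketene (not isolated) | O=C=Cc1cc(=O)c(-c2cc(OC)c(OCc3ccccc3)c(CCC(C)(C)O[Si](C)(C)C(C)(C)C)c2OCc2ccccc2)co1 | intermediate
25 | 4‑(5‑Ar‑4‑oxo‑4H‑pyran‑2‑yl)‑3‑[(triisopropylsilyl)oxy]cyclobut‑2‑en‑1‑one, racemic (not isolated) | O=C1C=C(O[Si](C(C)C)(C(C)C)C(C)C)C1c1cc(=O)c(-c2cc(OC)c(OCc3ccccc3)c(CCC(C)(C)O[Si](C)(C)C(C)(C)C)c2OCc2ccccc2)co1 | intermediate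
26 | 4‑(5‑Ar‑4‑oxo‑4H‑pyran‑2‑yl)‑3‑[(triisopropylsilyl)oxy]buta‑1,3‑dien‑1‑one, ketene carbon and pyranone cis across C3=C4 (not isolated) | O=C=C/C(O[Si](C(C)C)(C(C)C)C(C)C)=C\c1cc(=O)c(-c2cc(OC)c(OCc3ccccc3)c(CCC(C)(C)O[Si](C)(C)C(C)(C)C)c2OCc2ccccc2)co1 | intermediate
27 | 3‑Ar‑7‑[(triisopropylsilyl)oxy]‑4H‑chromene‑4,5(4aH)‑dione, racemic (not isolated) | O=C1C=C(O[Si](C(C)C)(C(C)C)C(C)C)C=C2OC=C(c3cc(OC)c(OCc4ccccc4)c(CCC(C)(C)O[Si](C)(C)C(C)(C)C)c3OCc3ccccc3)C(=O)C12 | intermediate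
28 | 3‑Ar‑5‑hydroxy‑7‑[(triisopropylsilyl)oxy]‑4H‑chromen‑4‑one | COc1cc(-c2coc3cc(O[Si](C(C)C)(C(C)C)C(C)C)cc(O)c3c2=O)c(OCc2ccccc2)c(CCC(C)(C)O[Si](C)(C)C(C)(C)C)c1OCc1ccccc1 | intermediate
29 | 3‑[2,4‑bis(benzyloxy)‑3‑(3‑hydroxy‑3‑methylbutyl)‑5‑methoxyphenyl]‑5,7‑dihydroxy‑4H‑chromen‑4‑one | COc1cc(-c2coc3cc(O)cc(O)c3c2=O)c(OCc2ccccc2)c(CCC(C)(C)O)c1OCc1ccccc1 | intermediate
30 | 3‑[2,4‑dihydroxy‑3‑(3‑hydroxy‑3‑methylbutyl)‑5‑methoxyphenyl]‑5,7‑dihydroxy‑4H‑chromen‑4‑one (CNP0277410.0) | COc1cc(-c2coc3cc(O)cc(O)c3c2=O)c(O)c(CCC(C)(C)O)c1O | target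

Total step count: 15. Longest linear sequence: 12 steps (steps 1, 3, 4, 5, 6, 7, 9, 10, 11, 13, 14, 15, counted from 1).

Steps most likely to fail

Step 13 (Proposed new method). The pyranone chromophore may compete for light and photoisomerise, the ketene may be lost to dimerisation or to acylation of the product phenol before the [2+2] takes place, or the thermal ring opening may stall at the cyclobutenone. The fallback uses known chemistry and brings ring A in preformed; it sets out from boronate 11 and comes back at target 30. Commercial 1‑[2,4‑bis(benzyloxy)‑6‑hydroxyphenyl]ethan‑1‑one F1 would be condensed with N,N‑dimethylformamide dimethyl acetal (neat, 95 °C) to (E)‑1‑[2,4‑bis(benzyloxy)‑6‑hydroxyphenyl]‑3‑(dimethylamino)prop‑2‑en‑1‑one F2, whose iodine‑induced cyclisation (I2, CHCl3, rt) should give 5,7‑bis(benzyloxy)‑3‑iodo‑4H‑chromen‑4‑one F3. Suzuki–Miyaura coupling of F3 with 11 (Pd(OAc)2, SPhos, K3PO4, THF/H2O, 50 °C) should give 3‑Ar‑5,7‑bis(benzyloxy)‑4H‑chromen‑4‑one F4. TBAF (THF, 50 °C) would then free the tertiary alcohol to give 5,7‑bis(benzyloxy)‑3‑[2,4‑bis(benzyloxy)‑3‑(3‑hydroxy‑3‑methylbutyl)‑5‑methoxyphenyl]‑4H‑chromen‑4‑one F5, and hydrogenolysis of the four benzyl ethers (H2, Pd/C, EtOAc/MeOH) gives 30.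

Step 12. Oxygen transfer to the acetylide may be incomplete, ethynyllithium may disproportionate to the unreactive dilithium acetylide, silylation may go to carbon or the ynol ether may isomerise to a silylketene, and material may be lost when the sensitive ynol ether is isolated. The fallback generates the same ynolate by fragmentation instead of oxidation; it replaces acetylene 20 as the carbon source and comes back to the route at lithium ethynolate 22, and hence 23. Commercial 3‑phenylisoxazole F6 would be lithiated at C5 (n‑BuLi, THF, −78 °C) to 5‑lithio‑3‑phenylisoxazole F7, which on warming to about 0 °C should cleave into benzonitrile and 22. Silylation with TIPSOTf at −78 °C, as in step 12, then gives 23, which is separated from benzonitrile by distillation.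

Step 9. The hindered, electron‑rich boronate may protodeboronate, the enol triflate may hydrolyse, or hydroxide may open the pyranone in the aqueous base. The fallback is an anhydrous, base‑free Negishi coupling; it sets out from bromide 10 and triflate 13 and comes back at 14. Triflate 13 would be silylated (TBSCl, imidazole, DMF) to 6‑{[(tert‑butyldimethylsilyl)oxy]methyl}‑4‑oxo‑4H‑pyran‑3‑yl trifluoromethanesulfonate F8. Bromine–lithium exchange on 10 (n‑BuLi, THF, −78 °C) gives the aryllithium Ar–Li F9, which ZnCl2 converts into the arylzinc chloride Ar–ZnCl F10. Coupling of F10 with F8 (Pd(OAc)2, SPhos, THF, rt → 40 °C) should give 5‑Ar‑2‑{[(tert‑butyldimethylsilyl)oxy]methyl}‑4H‑pyran‑4‑one F11, and HF·pyridine (THF/pyridine, 0 °C) should cleave the primary silyl ether selectively, leaving the tertiary one, to give 14.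

Further compounds
F1 | step 13 | 1‑[2,4‑bis(benzyloxy)‑6‑hydroxyphenyl]ethan‑1‑one (purchased) | CC(=O)c1c(O)cc(OCc2ccccc2)cc1OCc1ccccc1
F2 | step 13 | (E)‑1‑[2,4‑bis(benzyloxy)‑6‑hydroxyphenyl]‑3‑(dimethylamino)prop‑2‑en‑1‑one | CN(C)/C=C/C(=O)c1c(O)cc(OCc2ccccc2)cc1OCc1ccccc1
F3 | step 13 | 5,7‑bis(benzyloxy)‑3‑iodo‑4H‑chromen‑4‑one | O=c1c(I)coc2cc(OCc3ccccc3)cc(OCc3ccccc3)c12
F4 | step 13 | 3‑Ar‑5,7‑bis(benzyloxy)‑4H‑chromen‑4‑one | COc1cc(-c2coc3cc(OCc4ccccc4)cc(OCc4ccccc4)c3c2=O)c(OCc2ccccc2)c(CCC(C)(C)O[Si](C)(C)C(C)(C)C)c1OCc1ccccc1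
F5 | step 13 | 5,7‑bis(benzyloxy)‑3‑[2,4‑bis(benzyloxy)‑3‑(3‑hydroxy‑3‑methylbutyl)‑5‑methoxyphenyl]‑4H‑chromen‑4‑one | COc1cc(-c2coc3cc(OCc4ccccc4)cc(OCc4ccccc4)c3c2=O)c(OCc2ccccc2)c(CCC(C)(C)O)c1OCc1ccccc1
F6 | step 12 | 3‑phenylisoxazole (purchased) | c1ccc(-c2ccon2)cc1
F7 | step 12 | 5‑lithio‑3‑phenylisoxazole | [Li]c1cc(-c2ccccc2)no1
F8 | step 9 | 6‑{[(tert‑butyldimethylsilyl)oxy]methyl}‑4‑oxo‑4H‑pyran‑3‑yl trifluoromethanesulfonate | CC(C)(C)[Si](C)(C)OCc1cc(=O)c(OS(=O)(=O)C(F)(F)F)co1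
F9 | step 9 | aryllithium Ar–Li | COc1cc([Li])c(OCc2ccccc2)c(CCC(C)(C)O[Si](C)(C)C(C)(C)C)c1OCc1ccccc1
F10 | step 9 | arylzinc chloride Ar–ZnCl | COc1cc([Zn]Cl)c(OCc2ccccc2)c(CCC(C)(C)O[Si](C)(C)C(C)(C)C)c1OCc1ccccc1
F11 | step 9 | 5‑Ar‑2‑{[(tert‑butyldimethylsilyl)oxy]methyl}‑4H‑pyran‑4‑one | COc1cc(-c2coc(CO[Si](C)(C)C(C)(C)C)cc2=O)c(OCc2ccccc2)c(CCC(C)(C)O[Si](C)(C)C(C)(C)C)c1OCc1ccccc1
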